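## Retrosynthetic overview

1. Target 21 comes from silyl ether 20 by desilylation in the work-up. The only ring made, the 11-membered carbocycle, is closed last at C4–C5: hydrogen-atom transfer to the isopropenyl group of open-chain enal 19 gives a tertiary radical, chromium captures it, and the alkylchromium adds to the aldehyde.
2. Enal 19 comes from PMB ether 17 by oxidative PMB removal and oxidation at C1.
3. Ester 17 is assembled in one flask from aldehyde 7, the alkenyl metal derived from alkyne 9, and acid chloride 14; the C–O stereocentre is set here.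
4. Aldehyde 7 comes from alkyne 3 (methylalumination, ethylene oxide, oxidation); 3 comes from bromide 1 and acetylide 2.
5. Acid chloride 14 comes from 4-bromophenol 10; alkyne 9 comes from but-2-yn-1-ol 8.

Assumption: 1, 2, 4, 8 and 10 are bought. Open-chain compounds are numbered as dodecatrienes (C1 becomes the free carbinol carbon, C4 is the ester carbon, C11 becomes the gem-dimethyl carbon); the macrocycle is numbered as in the name of 21.

## Route

Step 1
Reactants: 1 5-bromo-2-methylpent-1-ene; 2 lithium acetylide–ethylenediamine complex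
Product: 3 6-methylhept-6-en-1-yne
Conditions: DMSO, 10 °C → rt, 3 h
Reagents that add atoms: none
Why: SN2 alkylation of the acetylide by an unhindered primary bromide (acetylide alkylation); no stereocentre.

Step 2
Reactants: 3 6-methylhept-6-en-1-yne; 4 ethylene oxide
Product: 6 (3E)-4,8-dimethylnona-3,8-dien-1-ol, via alkenylalane 5 (not isolated)
Conditions: Al(CH3)3 (2 equiv), Cp2ZrCl2 (0.25 equiv), CH2Cl2, 0 °C → rt; evaporate; n-BuLi, hexane/THF, −30 °C; 4, −30 °C → rt; cold 1 M HCl
Reagents that add atoms: trimethylaluminium C[Al](C)C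
Why: Negishi zirconium-catalysed carboalumination adds CH3 and Al syn across the terminal alkyne, which fixes the E alkene (the 1,1-disubstituted alkene is inert), and the lithium alanate opens ethylene oxide with retention of alkene geometry.

Step 3
Reactants: 6 (3E)-4,8-dimethylnona-3,8-dien-1-ol
Product: 7 (3E)-4,8-dimethylnona-3,8-dienal
Conditions: Dess–Martin periodinane, NaHCO3, CH2Cl2, 0 °C, 1 h; used crude at once
Reagents that add atoms: none
Why: Buffered Dess–Martin oxidation stops at the aldehyde and at 0 °C does not move the alkene into conjugation; no stereocentre.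

Step 4
Reactants: 8 but-2-yn-1-ol
Product: 9 1-[(but-2-yn-1-yloxy)methyl]-4-methoxybenzene
Conditions: NaH, 4-methoxybenzyl chloride, Bu4NI (cat.), THF/DMF, 0 °C → rt
Reagents that add atoms: 4-methoxybenzyl chloride COc1ccc(CCl)cc1
Why: Williamson ether synthesis; the PMB ether survives the zirconium and zinc reagents of step 7 and is removed oxidatively in step 8.

Step 5
Reactants: 10 4-bromophenol
Product: 11 (4-bromophenoxy)(tert-butyl)dimethylsilane
Conditions: TBSCl, imidazole, DMF, rt
Reagents that add atoms: tert-butyldimethylsilyl chloride CC(C)(C)[Si](C)(C)Cl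
Why: Standard silylation of a phenol; the aryl silyl ether tolerates bromine–lithium exchange at −78 °C.

Step 6
Reactants: 11 (4-bromophenoxy)(tert-butyl)dimethylsilane
Product: 14 4-[(tert-butyldimethylsilyl)oxy]benzoyl chloride, via aryllithium 12 (not isolated), via lithium carboxylate 13 (not isolated)
Conditions: n-BuLi, THF, −78 °C; CO2, −78 °C → rt; evaporate; (COCl)2, DMF (cat.), CH2Cl2, 0 °C → rt; filter, evaporate, use crude
Reagents that add atoms: carbon dioxide O=C=O; oxalyl chloride O=C(Cl)C(=O)Cl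
Why: Bromine–lithium exchange, carboxylation of the aryllithium, and conversion of the lithium carboxylate into the acid chloride under acid-free conditions that keep the silyl ether.

Step 7
Reactants: 9 1-[(but-2-yn-1-yloxy)methyl]-4-methoxybenzene; 7 (3E)-4,8-dimethylnona-3,8-dienal; 14 4-[(tert-butyldimethylsilyl)oxy]benzoyl chloride
Product: 17 (2E,4R,6E)-1-[(4-methoxybenzyl)oxy]-3,7,11-trimethyldodeca-2,6,11-trien-4-yl 4-[(tert-butyldimethylsilyl)oxy]benzoate, via alkenylzirconocene 15 (not isolated), via zinc alkoxide 16 (not isolated)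
Conditions: 9 (1.6 equiv), Cp2Zr(H)Cl (1.5 equiv), CH2Cl2, rt; Zn(CH3)2 (1.5 equiv), toluene, −65 °C; (−)-MIB (10 mol %), 7 (1 equiv), −30 °C, 16 h; 14 (2 equiv), DMAP (0.2 equiv), 0 °C → rt
Reagents that add atoms: none
Why: Syn-hydrozirconation places zirconium on the methyl-bearing alkyne carbon (E alkenyl metal), and after Zr-to-Zn exchange the amino-alcohol-bound alkenylzinc adds to the Si face of 7 to set 4R (Wipf–Oppolzer alkenylzinc addition, same facial sense as dialkylzinc additions with this ligand); the zinc alkoxide is then acylated in the flask.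

Step 8
Reactants: 17 (2E,4R,6E)-1-[(4-methoxybenzyl)oxy]-3,7,11-trimethyldodeca-2,6,11-trien-4-yl 4-[(tert-butyldimethylsilyl)oxy]benzoate
Product: 19 (2E,4R,6E)-3,7,11-trimethyl-1-oxododeca-2,6,11-trien-4-yl 4-[(tert-butyldimethylsilyl)oxy]benzoate, via allylic alcohol 18 (not isolated)
Conditions: DDQ (1.3 equiv), CH2Cl2/pH 7 buffer (10:1), 0 °C; then PhI(OAc)2 (1.5 equiv), TEMPO (0.2 equiv), rt
Reagents that add atoms: none
Why: DDQ cleaves the PMB ether by benzylic hydride abstraction and TEMPO/PhI(OAc)2 then oxidises only the primary allylic alcohol to the E enal; C4 and the aryl silyl ether are untouched.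

Step 9
Reactants: 19 (2E,4R,6E)-3,7,11-trimethyl-1-oxododeca-2,6,11-trien-4-yl 4-[(tert-butyldimethylsilyl)oxy]benzoate
Product: 21 (1R,2E,4R,9E)-4-hydroxy-2,5,5,9-tetramethylcycloundeca-2,9-dien-1-yl 4-hydroxybenzoate, via silyl ether 20 (not isolated)
Conditions: (R,R)-[N,N′-bis(3,5-di-tert-butylsalicylidene)-1,2-cyclohexanediaminato]cobalt, Co(C36H52N2O2) (15 mol %), CrCl3(THF)3 (40 mol %), PhSiH3 (3 equiv), degassed THF, 25 °C, 19 added over 12 h by syringe pump (final 2 mM); concentrate; Bu4NF/AcOH (3 equiv each), THF, 0 °C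
Reagents that add atoms: none
Why: Proposed new method: the trivalent cobalt hydride formed from the salen complex and PhSiH3 transfers a hydrogen atom only to the 1,1-disubstituted alkene (the trisubstituted alkenes are too hindered or electron-poor for this bulky hydride), the tertiary C11 radical is captured by divalent chromium (formed by electron exchange with the divalent cobalt left behind, which is faster than 6-membered radical cyclisation onto C6=C7), and the tertiary alkylchromium adds 1,2 to the C1 aldehyde, with silane turning over both metals and capping the alkoxide; the closest known reactions are the intermolecular branch-selective cobalt/chromium hydrogen-atom-transfer coupling of unactivated alkenes with aldehydes and Nozaki–Hiyama–Kishi macrocyclisations. The new carbinol is predicted to be R because the tether must span one face of the s-trans enal while the C4–O bond eclipses C2=C3 (least A(1,2) strain with the C3 methyl); this is a conformational prediction, not a precedent. Fluoride then removes both silyl groups.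

## Compound list

1 | 5-bromo-2-methylpent-1-ene | C=C(C)CCCBr | starting material
2 | lithium acetylide–ethylenediamine complex | [Li]C#C.NCCN | starting material
3 | 6-methylhept-6-en-1-yne | C=C(C)CCCC#C | intermediate
4 | ethylene oxide | C1CO1 | starting material
5 | dimethyl[(1E)-2,6-dimethylhepta-1,6-dien-1-yl]alane | C=C(C)CCC/C(C)=C/[Al](C)C | intermediate
6 | (3E)-4,8-dimethylnona-3,8-dien-1-ol | C=C(C)CCC/C(C)=C/CCO | intermediate
7 | (3E)-4,8-dimethylnona-3,8-dienal | C=C(C)CCC/C(C)=C/CC=O | intermediate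
8 | but-2-yn-1-ol | CC#CCO | starting material
9 | 1-[(but-2-yn-1-yloxy)methyl]-4-methoxybenzene | CC#CCOCc1ccc(OC)cc1 | intermediate
10 | 4-bromophenol | Oc1ccc(Br)cc1 | starting material
11 | (4-bromophenoxy)(tert-butyl)dimethylsilane | CC(C)(C)[Si](C)(C)Oc1ccc(Br)cc1 | intermediate
12 | {4-[(tert-butyldimethylsilyl)oxy]phenyl}lithium | [Li]c1ccc(O[Si](C)(C)C(C)(C)C)cc1 | intermediate
13 | lithium 4-[(tert-butyldimethylsilyl)oxy]benzoate | [Li+].[O-]C(=O)c1ccc(O[Si](C)(C)C(C)(C)C)cc1 | intermediate
14 | 4-[(tert-butyldimethylsilyl)oxy]benzoyl chloride | O=C(Cl)c1ccc(O[Si](C)(C)C(C)(C)C)cc1 | intermediate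
15 | chloro{(2E)-4-[(4-methoxybenzyl)oxy]but-2-en-2-yl}zirconocene | C/C(=C\COCc1ccc(OC)cc1)[Zr](Cl)(C1C=CC=C1)C1C=CC=C1 | intermediate
16 | methylzinc (2E,4R,6E)-1-[(4-methoxybenzyl)oxy]-3,7,11-trimethyldodeca-2,6,11-trien-4-olate | C=C(C)CCC/C(C)=C/C[C@@H](O[Zn]C)/C(C)=C/COCc1ccc(OC)cc1 | intermediate
17 | (2E,4R,6E)-1-[(4-methoxybenzyl)oxy]-3,7,11-trimethyldodeca-2,6,11-trien-4-yl 4-[(tert-butyldimethylsilyl)oxy]benzoate | C=C(C)CCC/C(C)=C/C[C@@H](OC(=O)c1ccc(O[Si](C)(C)C(C)(C)C)cc1)/C(C)=C/COCc1ccc(OC)cc1 | intermediate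
18 | (2E,4R,6E)-1-hydroxy-3,7,11-trimethyldodeca-2,6,11-trien-4-yl 4-[(tert-butyldimethylsilyl)oxy]benzoate | C=C(C)CCC/C(C)=C/C[C@@H](OC(=O)c1ccc(O[Si](C)(C)C(C)(C)C)cc1)/C(C)=C/CO | intermediate
19 | (2E,4R,6E)-3,7,11-trimethyl-1-oxododeca-2,6,11-trien-4-yl 4-[(tert-butyldimethylsilyl)oxy]benzoate | C=C(C)CCC/C(C)=C/C[C@@H](OC(=O)c1ccc(O[Si](C)(C)C(C)(C)C)cc1)/C(C)=C/C=O | intermediate
20 | (1R,2E,4R,9E)-2,5,5,9-tetramethyl-4-[(phenylsilyl)oxy]cycloundeca-2,9-dien-1-yl 4-[(tert-butyldimethylsilyl)oxy]benzoate | C/C1=C\C[C@@H](OC(=O)c2ccc(O[Si](C)(C)C(C)(C)C)cc2)/C(C)=C/[C@@H](O[SiH2]c2ccccc2)C(C)(C)CCC1 | intermediate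
21 | (1R,2E,4R,9E)-4-hydroxy-2,5,5,9-tetramethylcycloundeca-2,9-dien-1-yl 4-hydroxybenzoate | C/C1=C\C[C@@H](OC(=O)c2ccc(O)cc2)/C(C)=C/[C@@H](O)C(C)(C)CCC1 | target

## Step count and risks

Total: 9 steps. Longest linear sequence: 6 steps (1, 2, 3, 7, 8, 9).

Step 9 is the most likely to fail. The intramolecular cobalt/chromium closure is unprecedented; the radical may be reduced or cyclise onto C6=C7 before chromium captures it, the aldehyde may be hydrosilylated, and the facial selectivity at the new carbinol is only predicted. The fallback separates radical generation from the addition. It sets out from 17 and comes back at 21.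
- Cobalt-mediated hydrogen-atom-transfer hydrobromination of the isopropenyl group (Co(acac)2, t-BuOOH, Et3SiH, p-toluenesulfonyl bromide) gives tertiary bromide F1.
- The conditions of step 8 give bromo enal F2.
- Slow addition of F2 to excess CrCl2 with catalytic cobalt phthalocyanine, Co(C32H16N8), in DMF/THF closes the ring to macrocyclic alcohol F3, taken as a mixture at C4. Here divalent chromium abstracts bromine, captures the radical and adds to the aldehyde (Barbier type).
- Dess–Martin oxidation gives enone F4.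
- (S)-Me-CBS with BH3·SMe2 gives (4R)-alcohol F5, with the quaternary carbon acting as the large group.
- Bu4NF/AcOH gives 21.

Step 7 is the second risk. The hydrozirconation must be regioselective, the ee with an α-branched alkenylzinc and an enolisable β,γ-unsaturated aldehyde is uncertain, and the acylation is done in the same flask. The fallback sets the stereocentre by ketone reduction instead. It sets out from 9 (with 7) and comes back at 17.
- Hydrozirconation of 9 as before, quenched with I2, gives vinyl iodide F6.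
- Nozaki–Hiyama–Kishi coupling of F6 with 7 (CrCl2, NiCl2 cat., DMF) gives racemic allylic alcohol F7.
- Buffered Dess–Martin oxidation gives dienone F8.
- (S)-Me-CBS with catecholborane at −78 °C gives (4R)-alcohol F9, with the alkenyl group as the large group.
- Acylation with 14 (Et3N, DMAP) gives 17.

Step 2 is the third risk. Alanate openings of ethylene oxide give variable yields because methyl or butyl can transfer instead of the alkenyl group. The fallback uses an isolated iodide and an organolithium. It sets out from 3 and comes back at 6.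
- The same carboalumination, quenched with I2, gives vinyl iodide F10.
- t-BuLi (2 equiv, Et2O, −78 °C) gives alkenyllithium F11.
- F11 opens ethylene oxide 4 (BF3·OEt2, −78 °C) to give 6.

## Further compounds

F1 | step 9 | (2E,4R,6E)-11-bromo-1-[(4-methoxybenzyl)oxy]-3,7,11-trimethyldodeca-2,6-dien-4-yl 4-[(tert-butyldimethylsilyl)oxy]benzoate | CC(C)(Br)CCC/C(C)=C/C[C@@H](OC(=O)c1ccc(O[Si](C)(C)C(C)(C)C)cc1)/C(C)=C/COCc1ccc(OC)cc1
F2 | step 9 | (2E,4R,6E)-11-bromo-3,7,11-trimethyl-1-oxododeca-2,6-dien-4-yl 4-[(tert-butyldimethylsilyl)oxy]benzoate | CC(C)(Br)CCC/C(C)=C/C[C@@H](OC(=O)c1ccc(O[Si](C)(C)C(C)(C)C)cc1)/C(C)=C/C=O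
F3 | step 9 | (1R,2E,9E)-4-hydroxy-2,5,5,9-tetramethylcycloundeca-2,9-dien-1-yl 4-[(tert-butyldimethylsilyl)oxy]benzoate (C4 epimers) | C/C1=C\C[C@@H](OC(=O)c2ccc(O[Si](C)(C)C(C)(C)C)cc2)/C(C)=C/C(O)C(C)(C)CCC1
F4 | step 9 | (1R,2E,9E)-2,5,5,9-tetramethyl-4-oxocycloundeca-2,9-dien-1-yl 4-[(tert-butyldimethylsilyl)oxy]benzoate | C/C1=C\C[C@@H](OC(=O)c2ccc(O[Si](C)(C)C(C)(C)C)cc2)/C(C)=C/C(=O)C(C)(C)CCC1
F5 | step 9 | (1R,2E,4R,9E)-4-hydroxy-2,5,5,9-tetramethylcycloundeca-2,9-dien-1-yl 4-[(tert-butyldimethylsilyl)oxy]benzoate | C/C1=C\C[C@@H](OC(=O)c2ccc(O[Si](C)(C)C(C)(C)C)cc2)/C(C)=C/[C@@H](O)C(C)(C)CCC1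
F6 | step 7 | 1-({[(2E)-3-iodobut-2-en-1-yl]oxy}methyl)-4-methoxybenzene | C/C(I)=C\COCc1ccc(OC)cc1
F7 | step 7 | (2E,6E)-1-[(4-methoxybenzyl)oxy]-3,7,11-trimethyldodeca-2,6,11-trien-4-ol (racemic) | C=C(C)CCC/C(C)=C/CC(O)/C(C)=C/COCc1ccc(OC)cc1
F8 | step 7 | (2E,6E)-1-[(4-methoxybenzyl)oxy]-3,7,11-trimethyldodeca-2,6,11-trien-4-one | C=C(C)CCC/C(C)=C/CC(=O)/C(C)=C/COCc1ccc(OC)cc1
F9 | step 7 | (2E,4R,6E)-1-[(4-methoxybenzyl)oxy]-3,7,11-trimethyldodeca-2,6,11-trien-4-ol | C=C(C)CCC/C(C)=C/C[C@@H](O)/C(C)=C/COCc1ccc(OC)cc1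
F10 | step 2 | (1E)-1-iodo-2,6-dimethylhepta-1,6-diene | C=C(C)CCC/C(C)=C/I
F11 | step 2 | [(1E)-2,6-dimethylhepta-1,6-dien-1-yl]lithium | C=C(C)CCC/C(C)=C/[Li]
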